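## Retrosynthetic overview
1. The 2,7-dioxabicyclo[3.2.1]octan-3-one (THF ring, then δ-lactone/acylal) closes last from a hydroxy/acid/aldehyde triad. The triad comes from glycol cleavage of a sacrificial cyclopentane whose five carbons are those of a D-ribose-derived cyclopentenone; they become C1, C8, C5, C4 and C3 of the bicycle.
2. The C1(azulene)–C8(bicycle) bond is made by decarboxylative Giese addition of the tertiary hydroazulenyl radical to that enone. The C6/CO2Me arm is added by a glyoxylate aldol.
3. The hydroazulene comes from a one-flask Negishi coupling/divinylcyclopropane–Cope rearrangement. It joins a five-carbon 2-isobutenylcyclopropyl unit to a cyclopentenyl triflate, making C8–C8a, C3a–C4 and the seven-membered ring together.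
4. Enabling feature: in the seven-membered ring the sp2 carbon C8 (=CH2) and the quaternary C4 (CMe2) flank the ring-fusion bond C8a–C3a and are bridged by exactly three CH2 groups (C5–C7). This is the retron of a cyclohepta-1,4-diene, that is, of a cis-divinylcyclopropane with a temporary C6–C8 bond whose isobutenyl terminus is C4.
5. Ring order: cyclopentane (purchased) → temporary cyclopropane → seven-membered ring (key step) → sacrificial cyclopentane attached → THF and δ-lactone.

Key step: step 7

Remark 1: the ester-bearing quaternary carbon is carried in both configurations (2–4 racemic, 13–20 as C1 epimers). It is written without a descriptor because it becomes a planar radical in step 13, where its final configuration is set.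
Remark 2: 21, 23 (cracked to the monomer before use) and Bu3SnOTf are taken as purchasable. Azulene and bicyclooctane locants are used in the text.

Step 1
Reactants: 1 methyl 2-oxocyclopentane-1-carboxylate
Product: 2 methyl 1-methyl-2-oxocyclopentane-1-carboxylate (racemic)
Conditions: MeI, K2CO3, acetone, reflux
Reagents that add atoms: iodomethane CI
Why: C-alkylation of the stabilised β-keto ester enolate installs the methyl group of the future quaternary carbon, which is deliberately left racemic because it is erased in step 13.

Step 2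
Reactants: 2 methyl 1-methyl-2-oxocyclopentane-1-carboxylate
Product: 4 methyl 1-methyl-2-(trifluoromethylsulfonyloxy)cyclopent-2-ene-1-carboxylate (racemic), via potassium enolate 3 (not isolated)
Conditions: KHMDS, THF, −78 °C; PhNTf2, −78 → 0 °C
Reagents that add atoms: N-phenylbis(trifluoromethanesulfonimide) O=S(=O)(N(c1ccccc1)S(=O)(=O)C(F)(F)F)C(F)(F)F
Why: The ketone has α-hydrogens on one side only, so enol triflate formation should give a single regioisomer with the C=C exactly where the annulation is needed.

Step 3
Reactants: 5 prop-2-yn-1-ol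
Product: 7 (Z)-3-(tributylstannyl)prop-2-en-1-ol, via cyclic vinylalanate 6 (not isolated)
Conditions: LiAlH4, THF, 0 °C → rt; Bu3SnOTf, −78 °C → rt; aq. work-up
Reagents that add atoms: tributyltin triflate CCCC[Sn](CCCC)(CCCC)OS(=O)(=O)C(F)(F)F
Why: Hydroxyl-directed trans-hydroalumination gives the five-membered alanate, and Al→Sn exchange with retention should give only the Z-vinylstannane.

Step 4
Reactants: 7 (Z)-3-(tributylstannyl)prop-2-en-1-ol
Product: 8 [(1S,2S)-2-(tributylstannyl)cyclopropyl]methanol (cis)
Conditions: Et2Zn, CH2I2, DME, (4S,5S)-2-butyl-N,N,N′,N′-tetramethyl-1,3,2-dioxaborolane-4,5-dicarboxamide (1.1 equiv), CH2Cl2, −10 °C → rt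
Reagents that add atoms: diiodomethane ICI
Why: In this asymmetric Simmons–Smith cyclopropanation (Charette variant) the stereospecific syn methylene transfer turns the Z-alkene into the cis-cyclopropane, and the alkoxide-bound chiral dioxaborolane selects the alkene face (sense assigned by analogy with other allylic alcohols).

Step 5
Reactants: 8 [(1S,2S)-2-(tributylstannyl)cyclopropyl]methanol
Product: 9 (1S,2S)-2-(tributylstannyl)cyclopropane-1-carbaldehyde (cis)
Conditions: Dess–Martin periodinane, NaHCO3, CH2Cl2, 0 °C
Reagents that add atoms: none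
Why: Buffered Dess–Martin oxidation is neutral enough to leave the C–Sn bond and the epimerisable cis-aldehyde untouched.

Step 6
Reactants: 9 (1S,2S)-2-(tributylstannyl)cyclopropane-1-carbaldehyde
Product: 10 tributyl[(1S,2S)-2-(2-methylprop-1-en-1-yl)cyclopropyl]stannane (cis)
Conditions: i-PrPPh3I, n-BuLi, THF, 0 °C; then 9, −78 °C → rt
Reagents that add atoms: isopropyltriphenylphosphonium iodide CC(C)[P+](c1ccccc1)(c1ccccc1)c1ccccc1.[I-]
Why: Wittig olefination with the fast, non-stabilised isopropylidene ylide at low temperature should outrun epimerisation and brings in the future C4 with both methyl groups.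

Step 7
Reactants: 10 tributyl[(1S,2S)-2-(2-methylprop-1-en-1-yl)cyclopropyl]stannane; 4 methyl 1-methyl-2-(trifluoromethylsulfonyloxy)cyclopent-2-ene-1-carboxylate
Product: 14 methyl (3aS)-1,4,4-trimethyl-1,2,3,3a,4,7-hexahydroazulene-1-carboxylate (both C1 epimers), via cyclopropyllithium 11 (not isolated), via cyclopropylzinc chloride 12 (not isolated), via cis-divinylcyclopropane 13 (not isolated)
Conditions: n-BuLi, THF, −78 °C; ZnCl2, −78 → 0 °C; 4, Pd2(dba)3/SPhos (cat.), THF, 60 °C; then PhMe, 110 °C, same flask
Reagents that add atoms: none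
Why: Sn→Li→Zn exchange proceeds with retention at the configurationally stable cyclopropyl carbon and Negishi coupling with the enol triflate makes C8–C8a to give cis-dialkenylcyclopropane 13, which on heating undergoes the strain-driven divinylcyclopropane–cycloheptadiene (Cope) rearrangement that breaks the temporary C6–C8 bond and makes C3a–C4, the quaternary CMe2 centre. The closest known reaction type is seven-ring annulation by Pd-catalysed coupling of 2-alkenylcyclopropylzinc halides (or the cuprates) with alkenyl electrophiles followed by Cope rearrangement. The seven-membered ring closes by a concerted suprafacial [3,3] shift through the endo-boat transition state, the only one that can deliver a cis,cis-cyclohepta-1,4-diene. The single new stereocentre C3a is controlled by the two cyclopropane stereocentres, because in the boat the isobutenyl terminus can reach only one face of the cyclopentene carbon, so the (1S,2S) reagent should give (3aS). The step needs cis geometry in 13, which is secured by the Z-alkene, the stereospecific cyclopropanation and the retentive metal exchanges; it also has to tolerate the methyl group that points into the boat, which only raises the barrier and is answered by heating, while the configuration at the ester-bearing carbon plays no role.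

Step 8
Reactants: 14 methyl (3aS)-1,4,4-trimethyl-1,2,3,3a,4,7-hexahydroazulene-1-carboxylate
Product: 15 methyl (3aS)-1,4,4-trimethyl-1,2,3,3a,4,5,6,7-octahydroazulene-1-carboxylate
Conditions: H2 (1 atm), RhCl(PPh3)3 (cat.), benzene/EtOH, rt
Reagents that add atoms: none
Why: Homogeneous hydrogenation with Wilkinson's catalyst should reduce the cis-disubstituted C5=C6 alkene and leave the hindered trisubstituted C8=C8a alkene.

Step 9
Reactants: 15 methyl (3aS)-1,4,4-trimethyl-1,2,3,3a,4,5,6,7-octahydroazulene-1-carboxylate
Product: 17 methyl 8-hydroxy-1,4,4-trimethyldecahydroazulene-1-carboxylate (cis-fused; H-3a, H-8a and OH on one face), via alkylborane 16 (not isolated)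
Conditions: BH3·THF, 0 °C → rt; NaOH, H2O2, 0 °C
Reagents that add atoms: hydrogen peroxide OO
Why: In this hydroboration–oxidation boron goes to the less substituted C8 and the syn addition should occur on the face opposite the C4 quaternary carbon, which puts H-8a cis to H-3a.

Step 10
Reactants: 17 methyl 8-hydroxy-1,4,4-trimethyldecahydroazulene-1-carboxylate
Product: 18 methyl 1,4,4-trimethyl-8-oxodecahydroazulene-1-carboxylate (cis-fused)
Conditions: Dess–Martin periodinane, NaHCO3, CH2Cl2, 0 °C → rt
Reagents that add atoms: none
Why: Neutral Dess–Martin oxidation avoids enolisation of the new ketone, so C8a should keep its configuration.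

Step 11
Reactants: 18 methyl 1,4,4-trimethyl-8-oxodecahydroazulene-1-carboxylate
Product: 19 methyl 1,4,4-trimethyl-8-methylidenedecahydroazulene-1-carboxylate (cis-fused)
Conditions: Zn, CH2Br2, TiCl4, THF/CH2Cl2, 0 °C → rt
Reagents that add atoms: dibromomethane BrCBr
Why: Takai–Lombardo methylenation is non-basic, so it should not epimerise C8a, and it leaves the ester alone.

Step 12
Reactants: 19 methyl 1,4,4-trimethyl-8-methylidenedecahydroazulene-1-carboxylate
Product: 20 1,4,4-trimethyl-8-methylidenedecahydroazulene-1-carboxylic acid (cis-fused)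
Conditions: NaSEt, DMF, 100 °C; then 1 M HCl
Reagents that add atoms: none
Why: SN2 dealkylation at the ester methyl carbon avoids attack at the hindered acyl carbon and touches no stereocentre.

Step 13
Reactants: 20 1,4,4-trimethyl-8-methylidenedecahydroazulene-1-carboxylic acid; 21 (3aR,6aR)-2,2-dimethyl-3a,6a-dihydro-4H-cyclopenta[d][1,3]dioxol-4-one
Product: 22 β-(hydroazulen-1-yl) acetonide-protected dihydroxycyclopentanone (azulenyl group trans to the acetonide; new bond at azulene C1 cis to H-8a)
Conditions: Ir[dF(CF3)ppy]2(dtbbpy)PF6 (cat.), K2HPO4, DMF, blue LED, rt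
Reagents that add atoms: none
Why: In this photoredox decarboxylative Giese addition both acid epimers give one tertiary radical, which should bond on the convex face of the cis-hydroazulene (setting azulene C1) and on the enone face anti to the acetonide (setting bicycle C8).

Step 14
Reactants: 22 β-(hydroazulen-1-yl) acetonide-protected dihydroxycyclopentanone; 23 methyl glyoxylate
Product: 26 syn-aldol adduct (CH(OH)CO2Me arm trans to the azulenyl group), via lithium enolate 24 (not isolated), via titanium enolate 25 (not isolated)
Conditions: LDA, THF, −78 °C; ClTi(Oi-Pr)3, −78 → −40 °C; 23, −78 °C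
Reagents that add atoms: none
Why: Kinetic deprotonation occurs at the CH2, the aldehyde approaches anti to the neighbouring azulenyl group (bicycle C5), and triisopropoxytitanium enolates of cyclic ketones are syn-selective in the aldol addition (bicycle C6).

Step 15
Reactants: 26 syn-aldol adduct
Product: 27 TIPS ether of 26
Conditions: TIPSOTf, 2,6-lutidine, CH2Cl2, −78 → 0 °C
Reagents that add atoms: triisopropylsilyl triflate CC(C)[Si](C(C)C)(C(C)C)OS(=O)(=O)C(F)(F)F
Why: Silylation under non-nucleophilic base avoids retro-aldol and elimination, and it masks the hydroxyl with a group stable to the acid of step 17.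

Step 16
Reactants: 27 TIPS ether of 26
Product: 29 ring acetate (OAc cis to the acetonide and to the ester arm), via ring alcohol 28 (not isolated)
Conditions: NaBH4, CeCl3·7H2O, MeOH, −78 °C; crude, Ac2O, DMAP, pyridine, 0 °C
Reagents that add atoms: acetic anhydride CC(=O)OC(C)=O
Why: In the Luche reduction hydride should attack the convex face of the acetonide-fused cyclopentanone, opposite both adjacent substituents (setting bicycle C4), and immediate acetylation forestalls γ-lactonisation onto the methyl ester.

Step 17
Reactants: 29 ring acetate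
Product: 30 cis-1,2-diol
Conditions: 1 M HCl, THF, rt, short contact
Reagents that add atoms: none
Why: Acid hydrolysis of the acetonide is known to spare TIPS ethers, acetates and 1,1-disubstituted alkenes, and short contact limits acetyl migration.

Step 18
Reactants: 30 cis-1,2-diol
Product: 31 1,5-dialdehyde
Conditions: NaIO4, THF/pH 7 buffer, 0 °C → rt
Reagents that add atoms: none
Why: Periodate glycol cleavage opens the sacrificial ring under neutral conditions without touching the alkene or the α-stereocentres.

Step 19
Reactants: 31 1,5-dialdehyde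
Product: 32 α-acetoxy acid aldehyde (in equilibrium with its 6-hydroxy-δ-lactone form)
Conditions: NaClO2 (1.1 equiv), NaH2PO4, 2-methylbut-2-ene, t-BuOH/H2O, 0 °C
Reagents that add atoms: sodium chlorite [Na+].[O-]Cl=O
Why: In the Pinnick oxidation the electrophilic, unhindered α-acetoxy aldehyde should react before the aldehyde next to the neopentyl-type carbon, and the latter is then masked as the pseudo-acid lactol.

Step 20
Reactants: 32 α-acetoxy acid aldehyde
Product: 34 target CNP0215240.1, via lactol acid 33 (not isolated)
Conditions: HF·pyridine, THF, 0 °C → rt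
Reagents that add atoms: none
Why: Desilylation frees the hydroxyl, which closes the five-membered lactol, and the ether-stabilised oxocarbenium ion is captured by the cis side-chain acid (acylal formation) faster than Fischer lactonisation, the bridge fixing the acetal carbon C1.

## Compound list
1 | methyl 2-oxocyclopentane-1-carboxylate | COC(=O)C1CCCC1=O | starting material
2 | methyl 1-methyl-2-oxocyclopentane-1-carboxylate | COC(=O)C1(C)CCCC1=O | intermediate
3 | potassium enolate of 2 | COC(=O)C1(C)CCC=C1[O-].[K+] | intermediate
4 | methyl 1-methyl-2-(trifluoromethylsulfonyloxy)cyclopent-2-ene-1-carboxylate | COC(=O)C1(C)CCC=C1OS(=O)(=O)C(F)(F)F | intermediate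
5 | prop-2-yn-1-ol | C#CCO | starting material
6 | cyclic lithium (Z)-vinylalanate | [Li+].[AlH2-]1OCC=C1 | intermediate
7 | (Z)-3-(tributylstannyl)prop-2-en-1-ol | CCCC[Sn](CCCC)(CCCC)/C=C\CO | intermediate
8 | [(1S,2S)-2-(tributylstannyl)cyclopropyl]methanol | CCCC[Sn](CCCC)(CCCC)[C@H]1C[C@H]1CO | intermediate
9 | (1S,2S)-2-(tributylstannyl)cyclopropane-1-carbaldehyde | CCCC[Sn](CCCC)(CCCC)[C@H]1C[C@H]1C=O | intermediate
10 | tributyl[(1S,2S)-2-(2-methylprop-1-en-1-yl)cyclopropyl]stannane | CCCC[Sn](CCCC)(CCCC)[C@H]1C[C@H]1C=C(C)C | intermediate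
11 | cis-2-(2-methylprop-1-enyl)cyclopropyllithium | [Li][C@H]1C[C@H]1C=C(C)C | intermediate
12 | cis-2-(2-methylprop-1-enyl)cyclopropylzinc chloride | Cl[Zn][C@H]1C[C@H]1C=C(C)C | intermediate
13 | cis-divinylcyclopropane (cyclopentenyl/isobutenyl) | COC(=O)C1(C)CCC=C1[C@H]2C[C@H]2C=C(C)C | intermediate
14 | methyl (3aS)-1,4,4-trimethyl-1,2,3,3a,4,7-hexahydroazulene-1-carboxylate | COC(=O)C1(C)CC[C@@H]2C1=CCC=CC2(C)C | intermediate
15 | methyl (3aS)-1,4,4-trimethyl-1,2,3,3a,4,5,6,7-octahydroazulene-1-carboxylate | COC(=O)C1(C)CC[C@@H]2C1=CCCCC2(C)C | intermediate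
16 | C8 alkylborane | B[C@H]1CCCC(C)(C)[C@@H]2CCC(C)(C(=O)OC)[C@H]12 | intermediate
17 | methyl 8-hydroxy-1,4,4-trimethyldecahydroazulene-1-carboxylate (cis-fused) | O[C@H]1CCCC(C)(C)[C@@H]2CCC(C)(C(=O)OC)[C@H]12 | intermediate
18 | methyl 1,4,4-trimethyl-8-oxodecahydroazulene-1-carboxylate (cis-fused) | O=C1CCCC(C)(C)[C@@H]2CCC(C)(C(=O)OC)[C@H]12 | intermediate
19 | methyl 1,4,4-trimethyl-8-methylidenedecahydroazulene-1-carboxylate (cis-fused) | C=C1CCCC(C)(C)[C@@H]2CCC(C)(C(=O)OC)[C@H]12 | intermediate
20 | 1,4,4-trimethyl-8-methylidenedecahydroazulene-1-carboxylic acid (cis-fused) | C=C1CCCC(C)(C)[C@@H]2CCC(C)(C(=O)O)[C@H]12 | intermediate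
21 | (3aR,6aR)-2,2-dimethyl-3a,6a-dihydro-4H-cyclopenta[d][1,3]dioxol-4-one | O=C1C=C[C@H]2OC(C)(C)O[C@@H]12 | starting material
22 | Giese adduct ketone | C=C1CCCC(C)(C)[C@@H]2CC[C@@](C)([C@@H]3[C@H]4OC(C)(C)O[C@H]4C(=O)C3)[C@H]12 | intermediate
23 | methyl glyoxylate | O=CC(=O)OC | starting material
24 | lithium enolate of 22 | C=C1CCCC(C)(C)[C@@H]2CC[C@@](C)([C@@H]3[C@H]4OC(C)(C)O[C@H]4C([O-])=C3)[C@H]12.[Li+] | intermediate
25 | triisopropoxytitanium enolate of 22 | C=C1CCCC(C)(C)[C@@H]2CC[C@@](C)([C@@H]3[C@H]4OC(C)(C)O[C@H]4C(O[Ti](OC(C)C)(OC(C)C)OC(C)C)=C3)[C@H]12 | intermediate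
26 | syn-aldol adduct | C=C1CCCC(C)(C)[C@@H]2CC[C@@](C)([C@@H]3[C@H]4OC(C)(C)O[C@H]4C(=O)[C@H]3[C@H](C(=O)OC)O)[C@H]12 | intermediate
27 | TIPS ether of 26 | C=C1CCCC(C)(C)[C@@H]2CC[C@@](C)([C@@H]3[C@H]4OC(C)(C)O[C@H]4C(=O)[C@H]3[C@H](C(=O)OC)O[Si](C(C)C)(C(C)C)C(C)C)[C@H]12 | intermediate
28 | ring alcohol | C=C1CCCC(C)(C)[C@@H]2CC[C@@](C)([C@@H]3[C@H]4OC(C)(C)O[C@H]4[C@@H](O)[C@H]3[C@H](C(=O)OC)O[Si](C(C)C)(C(C)C)C(C)C)[C@H]12 | intermediate
29 | ring acetate | C=C1CCCC(C)(C)[C@@H]2CC[C@@](C)([C@@H]3[C@H]4OC(C)(C)O[C@H]4[C@@H](OC(C)=O)[C@H]3[C@H](C(=O)OC)O[Si](C(C)C)(C(C)C)C(C)C)[C@H]12 | intermediate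
30 | cis-1,2-diol | C=C1CCCC(C)(C)[C@@H]2CC[C@@](C)([C@@H]3[C@@H](O)[C@@H](O)[C@@H](OC(C)=O)[C@H]3[C@H](C(=O)OC)O[Si](C(C)C)(C(C)C)C(C)C)[C@H]12 | intermediate
31 | 1,5-dialdehyde | C=C1CCCC(C)(C)[C@@H]2CC[C@@](C)([C@H](C=O)[C@@H]([C@H](OC(C)=O)C=O)[C@H](C(=O)OC)O[Si](C(C)C)(C(C)C)C(C)C)[C@H]12 | intermediate
32 | α-acetoxy acid aldehyde (open form) | C=C1CCCC(C)(C)[C@@H]2CC[C@@](C)([C@H](C=O)[C@@H]([C@H](OC(C)=O)C(=O)O)[C@H](C(=O)OC)O[Si](C(C)C)(C(C)C)C(C)C)[C@H]12 | intermediate
33 | lactol acid (anomers) | C=C1CCCC(C)(C)[C@@H]2CC[C@@](C)([C@@H]3C(O)O[C@@H](C(=O)OC)[C@@H]3[C@H](OC(C)=O)C(=O)O)[C@H]12 | intermediate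
34 | CNP0215240.1 | C=C1CCCC(C)(C)[C@@H]2CC[C@@](C)([C@@H]3[C@@H]4OC(=O)[C@@H](OC(C)=O)[C@H]3[C@H](C(=O)OC)O4)[C@H]12 | target

Total step count: 20. Longest linear sequence: 18 steps (5 → 34, steps 3–20).

## Steps most likely to fail

**Step 7.** Oxidative addition and transmetalation at the triflate next to a quaternary carbon may be slow, so that protonation or homocoupling of the zinc reagent consumes it. The rearrangement may also stall because of the inward-pointing methyl group.
The fallback replaces cross-coupling by carbonyl addition and elimination. It sets out from 10 (lithiated to 11, then CeCl3) and ketone 2. 1,2-Addition gives the tertiary cyclopropyl carbinol F1. Syn-elimination with Burgess reagent in hot toluene can go only toward the ring CH2, because the alternative is a strained alkylidenecyclopropane. This gives 13, which rearranges in the same flask, and the route is rejoined at 14.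

**Step 19.** Discrimination between the two aldehydes may be lost, giving oxidation at the hindered terminus or over-oxidation to the diacid. Epimerisation α to the aldehydes is also possible.
The fallback differentiates the two carbons before the ring is opened, and it sets out from diol 30. The less hindered carbinol next to the CHOAc carbon has an unshielded C–H bond, whereas the other C–H lies under the azulenyl group. It is oxidised chemoselectively (cationic neocuproine–Pd catalyst, benzoquinone) to the α-hydroxy ketone F2. Aqueous NaIO4 cleavage of this ketol gives the acid and the aldehyde regiospecifically, and the route is rejoined at 32.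

**Step 20.** The freed hydroxyl may γ-lactonise onto the carboxylic acid instead of engaging the aldehyde, and acid may move the exocyclic alkene into the ring.
The fallback changes from acid-catalysed substitution at the acetal carbon to acyl activation, and it sets out from 32. Buffered fluoride (TBAF/AcOH) removes the silyl group and 33 is isolated as the lactol. The acid is then activated (carbodiimide or 2,4,6-trichlorobenzoyl chloride, no strong acid) to esterify the anomeric hydroxyl, and the route is rejoined at 34.

Further compounds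
F1 | step 7 | methyl 2-hydroxy-1-methyl-2-[cis-2-(2-methylprop-1-enyl)cyclopropyl]cyclopentane-1-carboxylate | COC(=O)C1(C)CCCC1(O)[C@H]2C[C@H]2C=C(C)C
F2 | step 19 | α-hydroxy ketone from selective oxidation of 30 | C=C1CCCC(C)(C)[C@@H]2CC[C@@](C)([C@@H]3[C@@H](O)C(=O)[C@@H](OC(C)=O)[C@H]3[C@H](C(=O)OC)O[Si](C(C)C)(C(C)C)C(C)C)[C@H]12
F0 | step 20 | none | none
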